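Count the target in mol per litre, not in percent of the charge, and the two earlier runs begin to read alike.

| flask | substrate | coupling partner | remark | time |
|---|---|---|---|---|
| red | 0.38 M | 0.325 M | run made earlier |  |
| teal | 0.50 M | 0.325 M | run made earlier |  |
| larch | 0.25 M | 0.330 M |  | 8.0 h |
| cedar | 0.25 M | 0.420 M |  | 8.0 h |
| birch | 0.25 M | 0.550 M |  | 8.0 h |

| run | time / h | target / % |
|---|---|---|
| red | 0.417 | 15 |
| red | 0.667 | 10 |
| red | 1.00 | 4 |
| red | 2.00 | 3 |
| red | 3.00 | 0 |
| red | 5.00 | 0 |
| teal | 0.833 | 4 |
| teal | 1.50 | 2 |
| teal | 2.50 | 0 |
| teal | 3.00 | 1 |
| teal | 4.00 | 0 |
| teal | 5.00 | 1 |

(each reading ± 1.5 percentage points)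

- percentages count the substrate that a species holds: one side product B counts as two

1. which of the two there is more of at the end, counted by the substrate in each, larch (side product B / target)
2. which of the two there is more of at the end, counted by the substrate in each, cedar (side product B / target)
3. which of the two there is more of at the end, counted by the substrate in each, birch (side product B / target)
4. final target, as a percentage of the substrate charged, in larch
5. final target, as a percentage of the substrate charged, in cedar
6. final target, as a percentage of the substrate charged, in birch

Suppose target is lost by a second-order step, dc_target/dt = −κ · c_target · c_target. That rate integrates in closed form to a straight line in the reciprocal: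

1/c_target(t) = 1/c_target(start) + κ · (t − start)

The red run, between its readings at 0.417 h and 1.00 h, gives

κ = (65.8 M⁻¹ − 17.5 M⁻¹) / 0.583 h = 1.38 M⁻¹ min⁻¹

The teal run, between 0.833 h and 1.50 h, gives 1.25 M⁻¹ min⁻¹. I carry κ, the reciprocal climb of target. The two runs read about the same despite their different substrate charges, but κ stays rough, since readings as low as 2% carry a scatter of 1.5 percentage points.

Larch looks nearly the same as the red run: coupling partner 0.330 M against 0.325 M, but substrate 0.25 M against 0.38 M. By 8.0 h the climb κt stands far above the early reciprocal, so the start drops out:

c_target(t) ≈ 1/(κ t)

For the red run at 5.00 h this is 0.00242 M, or 0.636% of its charge, which its reading of 0% cannot tell from nothing. For larch at 8.0 h my reckoning gives 0.00151 M, or 0.604%. It is the same line read later and against a smaller charge. Neither run varied the coupling partner, so I carry no partner term and expect this figure for cedar and birch too. That figure lies under the scatter, so watch the first hours and plot the reciprocal there.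

The forecast puts side product B ahead in larch, cedar and birch, with target at 15%, 22% and 32%, reasoning that “More partner favours forming target over its loss”. My reckoning differs: it is flat across the flasks and lower.

    substrate + coupling partner ⇌ target (K = 21.0 M⁻¹, k = 0.500 M⁻¹ min⁻¹)
    2 coupling partner → side product A (k = 0.180 M⁻¹ min⁻¹)
    substrate + target → side product B (k = 0.420 M⁻¹ min⁻¹)
    coupling partner → decomposition product (k = 3.30 × 10⁻⁵ min⁻¹)

The flasks give 0.537%, 0.554% and 0.567% of target against my 0.604%, while side product B holds 94.4% in larch, as the forecast chose. Part of why larch ends so low is two steps acting together: with the back reaction taken away larch ends at 30.7%, and with the path from substrate + target to side product B taken away at 24.9%. Now take the neighbour of larch with 1.3 M of coupling partner, its other charges and time as in larch: κ again gives 0.604% at 8.0 h, and the computed flask gives 0.595%.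

(Readings and results stem from a simulated flask from invented constants; scatter was added.)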